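**Retrosynthetic overview** (ring atoms: C1 quaternary with methyl C10 and chlorovinyl C8=C9; C2; C3 with Br and C7H2Br; C4 with Cl; C5; C6 with Cl)
- Target 20 comes from Br2 addition to the exocyclic C3=C7 alkene of 19, made by methylenation of α-chloro ketone 18. C4–Cl is installed by axial bromination and chloride inversion, and the (Z)-chlorovinyl group is made from a vinyl group through the chloroalkyne.
- C5 loses its oxygen after ring closure (mesylate elimination, copper hydride conjugate reduction).
- The only ring (C1–C6) is closed at C4–C5 by a proline aldol of the acyclic chloro keto-aldehyde 7. The feature used is that C6 carries Cl and H next to the C5 aldehyde and next to quaternary C1: it can epimerise, cannot lose HCl, and C5 is the electrophile for the C4 enamine, so ring closure and control of C6 happen together.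
- 7 comes from NCS chlorination of enol ether 6, which comes from one-carbon homologation of aldehyde 5. C1 is set by palladium-catalysed asymmetric allylic alkylation of isoprene monoepoxide 1 with methyl acetoacetate 2.

Key step: step 6

Assumption: the (R,R) enantiomer of the ligand in step 1 is taken as the one that gives the (3R) adduct 3; if the sense of induction is opposite, the (S,S) ligand is used and nothing else changes.

**Step 1**
Reactants: 1 2-methyl-2-vinyloxirane (racemic); 2 methyl acetoacetate
Product: 3 methyl (3R)-2-acetyl-3-(hydroxymethyl)-3-methylpent-4-enoate (both C2 epimers, in equilibrium with its cyclic hemiketal)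
Conditions: Pd2(dba)3·CHCl3 (1 mol%), (1R,2R)-N,N'-bis[2-(diphenylphosphino)-1-naphthoyl]cyclohexane-1,2-diamine (3 mol%), CH2Cl2, rt
Reagents that add atoms: none
Why: Asymmetric allylic alkylation run as a dynamic kinetic asymmetric transformation: both enantiomers of 1 ionise with zerovalent palladium to an interconverting π-allyl alkoxide, the alkoxide deprotonates 2 and steers it to the substituted terminus, and the ligand fixes quaternary C1.

**Step 2**
Reactants: 3 methyl (3R)-2-acetyl-3-(hydroxymethyl)-3-methylpent-4-enoate
Product: 4 (4S)-4-(hydroxymethyl)-4-methylhex-5-en-2-one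
Conditions: 1 M H2SO4 (aq), 1,4-dioxane, 90 °C
Reagents that add atoms: none
Why: Ketonic cleavage of an acetoacetic ester (acid hydrolysis, then decarboxylation of the β-keto acid) removes the scrambled C2 centre of 3 and leaves quaternary C1 untouched.

**Step 3**
Reactants: 4 (4S)-4-(hydroxymethyl)-4-methylhex-5-en-2-one
Product: 5 (2S)-2-ethenyl-2-methyl-4-oxopentanal
Conditions: Dess–Martin periodinane, CH2Cl2, 0 °C to rt
Reagents that add atoms: none
Why: Dess–Martin oxidation of the primary alcohol, which is drawn from the hemiketal equilibrium; the aldehyde has no α-hydrogen, so C1 cannot epimerise.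

**Step 4**
Reactants: 5 (2S)-2-ethenyl-2-methyl-4-oxopentanal
Product: 6 (4S)-4-ethenyl-6-methoxy-4-methylhex-5-en-2-one (E/Z mixture)
Conditions: Ph3P(CH2OMe)Cl (1.2 equiv), KN(SiMe3)2 (1.1 equiv), THF, 0 °C; then 5, −78 to −20 °C
Reagents that add atoms: (methoxymethyl)triphenylphosphonium chloride, COC[P+](c1ccccc1)(c1ccccc1)c1ccccc1.[Cl-]
Why: Wittig methoxymethylenation adds C5; at low temperature the aldehyde should react well ahead of the neopentyl-flanked methyl ketone, and a slight deficit of base keeps the ketone from being enolised.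

**Step 5**
Reactants: 6 (4S)-4-ethenyl-6-methoxy-4-methylhex-5-en-2-one
Product: 7 (3S)-2-chloro-3-ethenyl-3-methyl-5-oxohexanal (both C2 epimers, used crude)
Conditions: NCS (1.05 equiv), THF/H2O 4:1, 0 °C
Reagents that add atoms: N-chlorosuccinimide, ClN1C(=O)CCC1=O; water, O
Why: Electrophilic chlorination of the enol ether and hydrolysis of the chloro oxocarbenium ion give the α-chloroaldehyde without any amine that could trigger the aldol early; C6 is formed without control, which is harmless because step 6 equilibrates it.

**Step 6**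
Reactants: 7 (3S)-2-chloro-3-ethenyl-3-methyl-5-oxohexanal
Product: 8 (3S,4R,5S)-4-chloro-3-ethenyl-5-hydroxy-3-methylcyclohexan-1-one
Conditions: L-proline (30 mol%), DMSO, 20 °C
Reagents that add atoms: none
Why: Proposed new method: proline condenses with the methyl ketone to the less substituted enamine C3=C4, C4 adds to the C5 aldehyde while the carboxylic acid hydrogen-bonds the aldehyde oxygen, and hydrolysis of the iminium ion frees the catalyst; the closest known reactions are the intermolecular proline aldol of α-chloroaldehydes with dynamic kinetic resolution and the enolendo proline aldol cyclisation of the Hajos–Parrish type. The ring C1–C6 closes in the 6-(enolendo)-exo-trig mode through a half-chair in which the aldehyde oxygen must stand axial to reach the acid. C5 is set by the catalyst: in the anti enamine of L-proline the acid lies on the ring face that carries the vinyl group of C1, so the oxygen ends on that face (5S), by the same model that accounts for the sense of the Hajos–Parrish closure. C6 is set relative to C5 by the polar Felkin–Anh preference: the epimer whose C–Cl bond is equatorial and anti to the forming C4–C5 bond should close faster and give the chloride cis to the hydroxyl (4R in 8, which is C6 = S of the target), while the slower epimer returns to the pool through the aldehyde enamine or enol. The step needs epimerisation at C6 to outrun closure of the mismatched epimer; this is helped because the amine meets the aldehyde faster than the hindered ketone and because quaternary C1 leaves no β-hydrogen for loss of HCl. Methyl and vinyl on C1 are near-equal in size, so C1 should not compete with the catalyst.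

**Step 7**
Reactants: 8 (3S,4R,5S)-4-chloro-3-ethenyl-5-hydroxy-3-methylcyclohexan-1-one
Product: 10 (4S,5S)-4-chloro-5-ethenyl-5-methylcyclohex-2-en-1-one, via mesylate 9 (not isolated)
Conditions: MsCl (1.3 equiv), Et3N (3 equiv), CH2Cl2, −20 to 0 °C
Reagents that add atoms: none
Why: Mesylation followed by E1cB elimination through the C4 enolate removes the C5 oxygen as the C4=C5 enone; fast trapping of the hydroxyl prevents retro-aldol, and cold, short contact with the amine should keep the γ-centre C6.

**Step 8**
Reactants: 10 (4S,5S)-4-chloro-5-ethenyl-5-methylcyclohex-2-en-1-one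
Product: 11 (3S,4S)-4-chloro-3-ethenyl-3-methylcyclohexan-1-one
Conditions: [(Ph3P)CuH]6 (0.4 equiv), H2O (5 equiv), THF, rt
Reagents that add atoms: none
Why: Copper hydride conjugate reduction delivers hydride to C5 and the copper enolate is protonated by water at once, so the isolated vinyl group and the C6 chloride are left alone and the enolate has no time to displace the γ-chloride.

**Step 9**
Reactants: 11 (3S,4S)-4-chloro-3-ethenyl-3-methylcyclohexan-1-one
Product: 12 (1S,2S)-2-chloro-1-methyl-5-oxocyclohexane-1-carbaldehyde
Conditions: O3, CH2Cl2/MeOH, −78 °C; Me2S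
Reagents that add atoms: ozone, [O-][O+]=O
Why: Ozonolysis with reductive work-up cleaves the only alkene to the C8 aldehyde, which has no α-hydrogen.

**Step 10**
Reactants: 12 (1S,2S)-2-chloro-1-methyl-5-oxocyclohexane-1-carbaldehyde
Product: 13 (3S,4S)-4-chloro-3-ethynyl-3-methylcyclohexan-1-one
Conditions: dimethyl (1-diazo-2-oxopropyl)phosphonate, K2CO3, MeOH, 0 °C to rt
Reagents that add atoms: dimethyl (1-diazo-2-oxopropyl)phosphonate, CC(=O)C(=[N+]=[N-])P(=O)(OC)OC
Why: Seyferth–Gilbert homologation with the Ohira–Bestmann reagent adds C9; under K2CO3/MeOH aldehydes react while ketones do not.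

**Step 11**
Reactants: 13 (3S,4S)-4-chloro-3-ethynyl-3-methylcyclohexan-1-one
Product: 14 (3S,4S)-4-chloro-3-(chloroethynyl)-3-methylcyclohexan-1-one
Conditions: NCS (1.2 equiv), AgOAc (10 mol%), acetone, rt
Reagents that add atoms: N-chlorosuccinimide, ClN1C(=O)CCC1=O
Why: Silver-acetylide-mediated electrophilic chlorination of the terminal alkyne proceeds without strong base, so the ketone and the alkyl chloride should survive.

**Step 12**
Reactants: 14 (3S,4S)-4-chloro-3-(chloroethynyl)-3-methylcyclohexan-1-one
Product: 15 (3S,4S)-4-chloro-3-[(Z)-2-chloroethenyl]-3-methylcyclohexan-1-one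
Conditions: KO2CN=NCO2K, AcOH, MeOH, rt
Reagents that add atoms: none
Why: Diimide reduction transfers two hydrogens to the same side of the chloroalkyne, which gives only the Z-chloroalkene, and diimide does not reduce ketones or C–Cl bonds.

**Step 13**
Reactants: 15 (3S,4S)-4-chloro-3-[(Z)-2-chloroethenyl]-3-methylcyclohexan-1-one
Product: 16 {[(4S,5S)-4-chloro-5-[(Z)-2-chloroethenyl]-5-methylcyclohex-1-en-1-yl]oxy}trimethylsilane
Conditions: LiN(SiMe3)2, Me3SiCl (present from the start), THF, −78 °C
Reagents that add atoms: chlorotrimethylsilane, C[Si](C)(C)Cl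
Why: Kinetic enolisation with in situ silylation takes the proton from the open C4 methylene and not from the neopentyl C2, which fixes the regiochemistry of the halogenation.

**Step 14**
Reactants: 16 {[(4S,5S)-4-chloro-5-[(Z)-2-chloroethenyl]-5-methylcyclohex-1-en-1-yl]oxy}trimethylsilane
Product: 17 (2S,4S,5S)-2-bromo-4-chloro-5-[(Z)-2-chloroethenyl]-5-methylcyclohexan-1-one
Conditions: NBS, THF, −78 °C
Reagents that add atoms: N-bromosuccinimide, BrN1C(=O)CCC1=O
Why: Electrophilic bromination of the silyl enol ether by axial attack at C4 on the face away from the C6 chlorine should give the axial bromide trans to C6–Cl, which is the C4 configuration opposite to the one the target needs.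

**Step 15**
Reactants: 17 (2S,4S,5S)-2-bromo-4-chloro-5-[(Z)-2-chloroethenyl]-5-methylcyclohexan-1-one
Product: 18 (2R,4S,5S)-2,4-dichloro-5-[(Z)-2-chloroethenyl]-5-methylcyclohexan-1-one
Conditions: LiCl (3 equiv), DMF, 0 °C to rt
Reagents that add atoms: lithium chloride, [Li+].[Cl-]
Why: Finkelstein SN2 exchange at the carbonyl-activated axial C–Br bond inverts C4 and places chlorine equatorial and cis to the C6 chlorine (C4 = R of the target); the equatorial chloride of the now locked chair is poorly aligned for further exchange.

**Step 16**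
Reactants: 18 (2R,4S,5S)-2,4-dichloro-5-[(Z)-2-chloroethenyl]-5-methylcyclohexan-1-one
Product: 19 (1S,2S,4R)-2,4-dichloro-1-[(Z)-2-chloroethenyl]-1-methyl-5-methylidenecyclohexane
Conditions: Cp2Ti(μ-Cl)(μ-CH2)AlMe2 (Tebbe reagent), pyridine (cat.), THF/toluene, −40 to 0 °C
Reagents that add atoms: Tebbe reagent, written as its components C=[Ti](C1C=CC=C1)C1C=CC=C1.C[Al](C)Cl
Why: Tebbe methylenation (titanium methylidene cycloaddition and cycloreversion) adds C7 without base and without a reducing metal, so the α-chloro centre C4 is neither enolised nor dechlorinated.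

**Step 17**
Reactants: 19 (1S,2S,4R)-2,4-dichloro-1-[(Z)-2-chloroethenyl]-1-methyl-5-methylidenecyclohexane
Product: 20 (1S,2R,4S,5S)-1-bromo-1-(bromomethyl)-2,4-dichloro-5-[(Z)-2-chloroethenyl]-5-methylcyclohexane (target)
Conditions: Br2 (1.0 equiv), CH2Cl2, −78 °C, dark
Reagents that add atoms: bromine, BrBr
Why: Electrophilic bromination: the bromonium ion should form on the open equatorial face of the exocyclic alkene and bromide should open it at tertiary C3 by axial attack, giving axial C3–Br (S) with equatorial CH2Br, while the deactivated chloroalkene does not react with one equivalent.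

**Compound list**
1 | 2-methyl-2-vinyloxirane (isoprene monoepoxide, racemic) | CC1(CO1)C=C | starting material
2 | methyl acetoacetate | CC(=O)CC(=O)OC | starting material
3 | methyl (3R)-2-acetyl-3-(hydroxymethyl)-3-methylpent-4-enoate (both C2 epimers) | C[C@@](CO)(C=C)C(C(C)=O)C(=O)OC | intermediate
4 | (4S)-4-(hydroxymethyl)-4-methylhex-5-en-2-one | C[C@@](CO)(C=C)CC(C)=O | intermediate
5 | (2S)-2-ethenyl-2-methyl-4-oxopentanal | C[C@@](C=O)(C=C)CC(C)=O | intermediate
6 | (4S)-4-ethenyl-6-methoxy-4-methylhex-5-en-2-one (E/Z mixture) | C[C@@](C=COC)(C=C)CC(C)=O | intermediate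
7 | (3S)-2-chloro-3-ethenyl-3-methyl-5-oxohexanal (both C2 epimers) | C[C@@](C(Cl)C=O)(C=C)CC(C)=O | intermediate
8 | (3S,4R,5S)-4-chloro-3-ethenyl-5-hydroxy-3-methylcyclohexan-1-one | C[C@@]1(C=C)CC(=O)C[C@H](O)[C@@H]1Cl | intermediate
9 | (1S,2R,3S)-2-chloro-3-ethenyl-3-methyl-5-oxocyclohexyl methanesulfonate (not isolated) | C[C@@]1(C=C)CC(=O)C[C@H](OS(C)(=O)=O)[C@@H]1Cl | intermediate
10 | (4S,5S)-4-chloro-5-ethenyl-5-methylcyclohex-2-en-1-one | C[C@@]1(C=C)CC(=O)C=C[C@@H]1Cl | intermediate
11 | (3S,4S)-4-chloro-3-ethenyl-3-methylcyclohexan-1-one | C[C@@]1(C=C)CC(=O)CC[C@@H]1Cl | intermediate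
12 | (1S,2S)-2-chloro-1-methyl-5-oxocyclohexane-1-carbaldehyde | C[C@@]1(C=O)CC(=O)CC[C@@H]1Cl | intermediate
13 | (3S,4S)-4-chloro-3-ethynyl-3-methylcyclohexan-1-one | C[C@@]1(C#C)CC(=O)CC[C@@H]1Cl | intermediate
14 | (3S,4S)-4-chloro-3-(chloroethynyl)-3-methylcyclohexan-1-one | C[C@@]1(C#CCl)CC(=O)CC[C@@H]1Cl | intermediate
15 | (3S,4S)-4-chloro-3-[(Z)-2-chloroethenyl]-3-methylcyclohexan-1-one | C[C@@]1(/C=C\Cl)CC(=O)CC[C@@H]1Cl | intermediate
16 | {[(4S,5S)-4-chloro-5-[(Z)-2-chloroethenyl]-5-methylcyclohex-1-en-1-yl]oxy}trimethylsilane | C[C@@]1(/C=C\Cl)CC(O[Si](C)(C)C)=CC[C@@H]1Cl | intermediate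
17 | (2S,4S,5S)-2-bromo-4-chloro-5-[(Z)-2-chloroethenyl]-5-methylcyclohexan-1-one | C[C@@]1(/C=C\Cl)CC(=O)[C@@H](Br)C[C@@H]1Cl | intermediate
18 | (2R,4S,5S)-2,4-dichloro-5-[(Z)-2-chloroethenyl]-5-methylcyclohexan-1-one | C[C@@]1(/C=C\Cl)CC(=O)[C@H](Cl)C[C@@H]1Cl | intermediate
19 | (1S,2S,4R)-2,4-dichloro-1-[(Z)-2-chloroethenyl]-1-methyl-5-methylidenecyclohexane | C[C@@]1(/C=C\Cl)CC(=C)[C@H](Cl)C[C@@H]1Cl | intermediate
20 | (1S,2R,4S,5S)-1-bromo-1-(bromomethyl)-2,4-dichloro-5-[(Z)-2-chloroethenyl]-5-methylcyclohexane | C[C@@]1(/C=C\Cl)C[C@@](Br)(CBr)[C@H](Cl)C[C@@H]1Cl | target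

**Step count:** 17 steps in total; the longest linear sequence is 17 steps (from 1 and 2).

**Steps most likely to fail**

Step 6 (proposed new method). Epimerisation at C6 of this β-quaternary aldehyde may be slower than ring closure, so that both epimers close and the selectivity at C6 is lost. The closure may also prefer the arrangement with C–Cl anti to C=O; in that case D-proline would be the matched catalyst, since C5 is erased in step 7 and only C6 counts. Fallback with known chemistry, setting out from 7: unselective aldol condensation with piperidinium acetate in toluene at 60 °C should give enone 10 together with its C4 epimer (4R,5S)-4-chloro-5-ethenyl-5-methylcyclohex-2-en-1-one F1. The two diastereomers are separated by chromatography, and F1 is returned to a mixture of both by γ-deprotonation with DBU (dienolate) and reprotonation, then separated again. The route is rejoined at 10.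

Step 17. Bromide has to enter C3 axially, past the axial chlorovinyl group on C1; opening of the bromonium ion at C7 or bromonium formation on the other face would give the C3 epimer. Fallback, setting out from 14: the sequence of steps 13 to 17 is run with the slim chloroethynyl group in place and the alkyne is reduced last.
- LiN(SiMe3)2/Me3SiCl gives {[(4S,5S)-4-chloro-5-(chloroethynyl)-5-methylcyclohex-1-en-1-yl]oxy}trimethylsilane F2.
- NBS gives (2S,4S,5S)-2-bromo-4-chloro-5-(chloroethynyl)-5-methylcyclohexan-1-one F3.
- LiCl in DMF gives (2R,4S,5S)-2,4-dichloro-5-(chloroethynyl)-5-methylcyclohexan-1-one F4.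
- Lombardo methylenation (Zn, CH2Br2, TiCl4, chosen because a titanium methylidene could add to the alkyne) gives (1S,2S,4R)-2,4-dichloro-1-(chloroethynyl)-1-methyl-5-methylidenecyclohexane F5.
- Br2 at −78 °C gives (1S,2R,4S,5S)-1-bromo-1-(bromomethyl)-2,4-dichloro-5-(chloroethynyl)-5-methylcyclohexane F6; the chloroalkyne should be inert to one equivalent and, being axial but linear, should not block C3.
- Diimide reduction (KO2CN=NCO2K, AcOH) of F6 then gives 20 directly.

Step 15. The halide exchange may be overtaken by dehydrobromination to the enone, or C4 may lose its configuration through enolisation or repeated exchange. Fallback, setting out from 16: chlorine is put in first and C4 is then set by C–H bond formation. NCS on 16 should give the axial chloride (2S,4S,5S)-2,4-dichloro-5-[(Z)-2-chloroethenyl]-5-methylcyclohexan-1-one F7. Deprotonation of F7 at C4 with LiN(SiMe3)2 at −78 °C and kinetic protonation of the chloro enolate by a hindered phenol, from the axial face away from the C6 chlorine, should leave chlorine equatorial. The route is rejoined at 18.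

**Further compounds**
F1 | step 6 | (4R,5S)-4-chloro-5-ethenyl-5-methylcyclohex-2-en-1-one | C[C@@]1(C=C)CC(=O)C=C[C@H]1Cl
F2 | step 17 | {[(4S,5S)-4-chloro-5-(chloroethynyl)-5-methylcyclohex-1-en-1-yl]oxy}trimethylsilane | C[C@@]1(C#CCl)CC(O[Si](C)(C)C)=CC[C@@H]1Cl
F3 | step 17 | (2S,4S,5S)-2-bromo-4-chloro-5-(chloroethynyl)-5-methylcyclohexan-1-one | C[C@@]1(C#CCl)CC(=O)[C@@H](Br)C[C@@H]1Cl
F4 | step 17 | (2R,4S,5S)-2,4-dichloro-5-(chloroethynyl)-5-methylcyclohexan-1-one | C[C@@]1(C#CCl)CC(=O)[C@H](Cl)C[C@@H]1Cl
F5 | step 17 | (1S,2S,4R)-2,4-dichloro-1-(chloroethynyl)-1-methyl-5-methylidenecyclohexane | C[C@@]1(C#CCl)CC(=C)[C@H](Cl)C[C@@H]1Cl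
F6 | step 17 | (1S,2R,4S,5S)-1-bromo-1-(bromomethyl)-2,4-dichloro-5-(chloroethynyl)-5-methylcyclohexane | C[C@@]1(C#CCl)C[C@@](Br)(CBr)[C@H](Cl)C[C@@H]1Cl
F7 | step 15 | (2S,4S,5S)-2,4-dichloro-5-[(Z)-2-chloroethenyl]-5-methylcyclohexan-1-one | C[C@@]1(/C=C\Cl)CC(=O)[C@@H](Cl)C[C@@H]1Cl
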